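**Strategy.** The oxolane is disconnected at its C2–C3 bond. C2 bears O1 and the 3-hydroxy-4,5-dimethoxyphenyl ring, so its C–H bonds are benzylic and ether-activated, and the C3 methyl can be carried as a methyl ester that stabilises a metal carbenoid at C3. A rhodium carbenoid at C3 therefore inserts into the ArCH2–O1 group, forming C2–C3, closing the tetrahydrofuran ring and fixing C2 cis to C5 in one operation; C3 is then settled by ester equilibration in the same flask. The precursor is an acyclic α-diazo ester: the (1R,2R) anti-crotylation product of 3,4,5-trimethoxybenzaldehyde (C5, C4), O-alkylated with the benzyl-protected aryl-CH2 group.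

Key step: step 10

Remarks
- Structure check: the target is (2S,3S,4R,5R), with the two aryl groups cis (C2, C5), the two methyl groups cis (C3, C4), and each aryl trans to the methyl next to it. The diazo ester 16 and the ring ester 18 carry exactly this connectivity and configuration; no structure needed correcting.
- Precursor design: a methyl ester is kept so that methoxide equilibration at C3 is degenerate. The C3 configuration from the insertion is not relied on. The diazo group is installed last, by benzoyl activation.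
- Assumption: (R)-TRIP is taken to direct Re-face crotylation of aryl aldehydes, giving the 1R carbinol. Should the opposite sense be found, the (S)-catalyst is used and nothing else changes.

**Route**

Step 1
Reactants: 1 3,4,5-trimethoxybenzaldehyde; 2 (E)-crotylboronic acid pinacol ester
Product: 4 (1R,2R)-2-methyl-1-(3,4,5-trimethoxyphenyl)but-3-en-1-ol, via pinacol borate ester 3 (not isolated)
Conditions: (R)-TRIP (5 mol %), toluene, −30 °C; aqueous work-up
Reagents that add atoms: none
Why: Chiral phosphoric acid-catalysed crotylboration through a closed chair (Zimmerman–Traxler) transition state, in which the (E)-boronate gives the anti relationship and the catalyst, hydrogen-bonded to a boronate oxygen, is expected to expose the Re face of the aldehyde, setting the future C5 and C4 as (1R,2R); the absolute sense is to be confirmed by Mosher ester analysis.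

Step 2
Reactants: 5 3-hydroxy-4,5-dimethoxybenzaldehyde
Product: 6 3-(benzyloxy)-4,5-dimethoxybenzaldehyde
Conditions: BnBr, K2CO3, DMF, rt
Reagents that add atoms: benzyl bromide, BrCc1ccccc1
Why: Williamson O-alkylation of the phenoxide (SN2 on benzyl bromide); the aldehyde is inert to carbonate.

Step 3
Reactants: 6 3-(benzyloxy)-4,5-dimethoxybenzaldehyde
Product: 7 [3-(benzyloxy)-4,5-dimethoxyphenyl]methanol
Conditions: NaBH4, MeOH, 0 °C
Reagents that add atoms: none
Why: Borohydride reduction of the aryl aldehyde to the benzylic alcohol; the aryl ethers are untouched.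

Step 4
Reactants: 7 [3-(benzyloxy)-4,5-dimethoxyphenyl]methanol
Product: 8 1-(benzyloxy)-5-(bromomethyl)-2,3-dimethoxybenzene
Conditions: PBr3 (0.4 equiv), CH2Cl2, 0 °C; used at once
Reagents that add atoms: phosphorus tribromide, BrP(Br)Br
Why: Bromination of the benzylic alcohol through its phosphite ester with SN2 displacement by bromide; the electron-rich bromide is not stored.

Step 5
Reactants: 4 (1R,2R)-2-methyl-1-(3,4,5-trimethoxyphenyl)but-3-en-1-ol; 8 1-(benzyloxy)-5-(bromomethyl)-2,3-dimethoxybenzene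
Product: 9 1-(benzyloxy)-2,3-dimethoxy-5-({[(1R,2R)-2-methyl-1-(3,4,5-trimethoxyphenyl)but-3-en-1-yl]oxy}methyl)benzene
Conditions: NaH, THF/DMF, 0 °C; then 8, Bu4NI (cat.), 0 °C → rt
Reagents that add atoms: none
Why: Williamson ether synthesis, the sodium alkoxide of 4 displacing the benzylic bromide under iodide catalysis; neither stereocentre of 4 is acidic, so both are retained.

Step 6
Reactants: 9 the homoallylic benzylic ether
Product: 11 (3R,4R)-4-{[3-(benzyloxy)-4,5-dimethoxyphenyl]methoxy}-3-methyl-4-(3,4,5-trimethoxyphenyl)butan-1-ol, via B-alkyl-9-BBN adduct 10 (not isolated)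
Conditions: 9-BBN, THF, 0 °C → rt; then aq. NaOH, H2O2, 0 °C
Reagents that add atoms: hydrogen peroxide, OO
Why: Brown hydroboration–oxidation, the bulky borane placing boron on the terminal carbon (anti-Markovnikov) and alkaline peroxide replacing boron by hydroxyl; the adjacent stereocentre is not touched.

Step 7
Reactants: 11 the primary alcohol
Product: 13 (3R,4R)-4-{[3-(benzyloxy)-4,5-dimethoxyphenyl]methoxy}-3-methyl-4-(3,4,5-trimethoxyphenyl)butanoic acid, via aldehyde 12 (not isolated)
Conditions: TEMPO (0.2 equiv), PhI(OAc)2 (2.2 equiv), MeCN/H2O 1:1, rt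
Reagents that add atoms: water, O
Why: Oxoammonium (TEMPO/PhI(OAc)2) oxidation of the primary alcohol to the aldehyde, whose hydrate is oxidised on to the acid; ethers and electron-rich rings are tolerated under these near-neutral conditions.

Step 8
Reactants: 13 the carboxylic acid
Product: 14 methyl (3R,4R)-4-{[3-(benzyloxy)-4,5-dimethoxyphenyl]methoxy}-3-methyl-4-(3,4,5-trimethoxyphenyl)butanoate
Conditions: MeI, K2CO3, DMF, rt
Reagents that add atoms: iodomethane, CI
Why: SN2 methylation of the carboxylate; basic conditions avoid acid-promoted ionisation of the benzylic ether at C4.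

Step 9
Reactants: 14 the methyl ester
Product: 16 methyl (3R,4R)-4-{[3-(benzyloxy)-4,5-dimethoxyphenyl]methoxy}-2-diazo-3-methyl-4-(3,4,5-trimethoxyphenyl)butanoate, via α-benzoyl ester 15 (not isolated)
Conditions: NaH, PhCO2Me, DME, reflux; aq. NH4Cl work-up; crude 15, 4-O2NC6H4SO2N3, DBU, CH2Cl2, 0 °C → rt
Reagents that add atoms: 4-nitrobenzenesulfonyl azide, [N-]=[N+]=NS(=O)(=O)c1ccc(cc1)[N+](=O)[O-]
Why: Crossed Claisen benzoylation followed by Regitz-type debenzoylative diazo transfer, in which the sulfonyl azide adds to the stabilised enolate and the benzoyl group leaves on the sulfonamide nitrogen; the β-stereocentre is not enolisable and is retained.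

Step 10
Reactants: 16 the α-diazo ester
Product: 18 methyl (2S,3S,4R,5R)-2-[3-(benzyloxy)-4,5-dimethoxyphenyl]-4-methyl-5-(3,4,5-trimethoxyphenyl)oxolane-3-carboxylate, via 2,3-cis C3-epimeric ester 17 (not isolated)
Conditions: Rh2(O2CCPh3)4 (1 mol %), CH2Cl2, −78 → −20 °C, slow addition of 16; then evaporate, NaOMe (0.3 equiv), MeOH, rt
Reagents that add atoms: none
Why: Loss of N2 from 16 at the Rh(II) carboxylate gives an electrophilic rhodium carbenoid at C3, which inserts in a concerted, hydride-transfer-like manner into one of the two ArCH2–O1 hydrogens, forming C2–C3 and moving that hydrogen to C3. The closest known reaction type is the Rh(II)-catalysed intramolecular 1,5 C–H insertion of α-diazo esters next to an ether oxygen, which gives 2-substituted tetrahydrofuran-3-carboxylates. The oxolane ring is closed by 1,5-insertion (C3 to C2 across C4–C5–O1) through a chair-like six-centre array C3–C4–C5–O1–C2–H. C2 is set in that array, where the C5 aryl, the C4 methyl and the C2 aryl all sit pseudo-equatorial so that the two aryl groups end up cis; C3 is set thermodynamically by methoxide, which is degenerate with the methyl ester, and the ester is expected to settle trans to the larger C2 aryl and cis to the C4 methyl, so any 17 should converge on 18. The step needs 1,5-insertion to outrun the 1,2-hydride shift from the tertiary C4–H and attack on the ortho carbon of the trimethoxyphenyl ring; the doubly activated C2–H (O1 lone pair and p-methoxy aryl), the methoxy group flanking that ortho carbon, and a bulky carboxylate ligand at low temperature are relied on for this.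

Step 11
Reactants: 18 the oxolane ester
Product: 19 [(2S,3R,4R,5R)-2-[3-(benzyloxy)-4,5-dimethoxyphenyl]-4-methyl-5-(3,4,5-trimethoxyphenyl)oxolan-3-yl]methanol
Conditions: LiAlH4, THF, 0 °C
Reagents that add atoms: none
Why: Hydride reduction of the ester to the primary alcohol; no stereocentre is affected (the C3 descriptor changes by priority only).

Step 12
Reactants: 19 the primary alcohol
Product: 20 [(2S,3R,4R,5R)-2-[3-(benzyloxy)-4,5-dimethoxyphenyl]-4-methyl-5-(3,4,5-trimethoxyphenyl)oxolan-3-yl]methyl methanesulfonate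
Conditions: MsCl, Et3N, CH2Cl2, 0 °C
Reagents that add atoms: methanesulfonyl chloride, CS(=O)(=O)Cl
Why: Sulfonylation of the primary alcohol to a leaving group.

Step 13
Reactants: 20 the mesylate
Product: 21 (2S,3S,4R,5R)-2-[3-(benzyloxy)-4,5-dimethoxyphenyl]-3,4-dimethyl-5-(3,4,5-trimethoxyphenyl)oxolane
Conditions: LiEt3BH, THF, 0 °C → rt
Reagents that add atoms: none
Why: SN2 displacement of the primary mesylate by hydride from the strongly nucleophilic triethylborohydride, turning CH2OMs into the C3 methyl group; C3 itself is not touched.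

Step 14
Reactants: 21 the benzyl ether
Product: 22 5-[(2S,3S,4R,5R)-3,4-dimethyl-5-(3,4,5-trimethoxyphenyl)oxolan-2-yl]-2,3-dimethoxyphenol (target)
Conditions: H2 (1 atm), 10 % Pd/C, EtOAc, rt, stopped at full conversion
Reagents that add atoms: none
Why: Heterogeneous hydrogenolysis of the aryl benzyl ether, which should cleave faster than the hindered secondary ring C–O bonds under neutral conditions.

**Compound list**

1 | 3,4,5-trimethoxybenzaldehyde | COc1cc(C=O)cc(OC)c1OC | starting material
2 | (E)-crotylboronic acid pinacol ester | C/C=C/CB1OC(C)(C)C(C)(C)O1 | starting material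
3 | 4,4,5,5-tetramethyl-2-{[(1R,2R)-2-methyl-1-(3,4,5-trimethoxyphenyl)but-3-en-1-yl]oxy}-1,3,2-dioxaborolane | CC1(C)OB(O[C@@H](c2cc(OC)c(OC)c(OC)c2)[C@H](C)C=C)OC1(C)C | intermediate
4 | (1R,2R)-2-methyl-1-(3,4,5-trimethoxyphenyl)but-3-en-1-ol | O[C@@H](c1cc(OC)c(OC)c(OC)c1)[C@H](C)C=C | intermediate
5 | 3-hydroxy-4,5-dimethoxybenzaldehyde | COc1cc(C=O)cc(O)c1OC | starting material
6 | 3-(benzyloxy)-4,5-dimethoxybenzaldehyde | COc1cc(C=O)cc(OCc2ccccc2)c1OC | intermediate
7 | [3-(benzyloxy)-4,5-dimethoxyphenyl]methanol | COc1cc(CO)cc(OCc2ccccc2)c1OC | intermediate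
8 | 1-(benzyloxy)-5-(bromomethyl)-2,3-dimethoxybenzene | COc1cc(CBr)cc(OCc2ccccc2)c1OC | intermediate
9 | 1-(benzyloxy)-2,3-dimethoxy-5-({[(1R,2R)-2-methyl-1-(3,4,5-trimethoxyphenyl)but-3-en-1-yl]oxy}methyl)benzene | COc1cc(CO[C@@H](c2cc(OC)c(OC)c(OC)c2)[C@H](C)C=C)cc(OCc3ccccc3)c1OC | intermediate
10 | 9-[(3R,4R)-4-{[3-(benzyloxy)-4,5-dimethoxyphenyl]methoxy}-3-methyl-4-(3,4,5-trimethoxyphenyl)butyl]-9-borabicyclo[3.3.1]nonane | COc1cc(CO[C@@H](c2cc(OC)c(OC)c(OC)c2)[C@H](C)CCB2C3CCCC2CCC3)cc(OCc4ccccc4)c1OC | intermediate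
11 | (3R,4R)-4-{[3-(benzyloxy)-4,5-dimethoxyphenyl]methoxy}-3-methyl-4-(3,4,5-trimethoxyphenyl)butan-1-ol | COc1cc(CO[C@@H](c2cc(OC)c(OC)c(OC)c2)[C@H](C)CCO)cc(OCc3ccccc3)c1OC | intermediate
12 | (3R,4R)-4-{[3-(benzyloxy)-4,5-dimethoxyphenyl]methoxy}-3-methyl-4-(3,4,5-trimethoxyphenyl)butanal | COc1cc(CO[C@@H](c2cc(OC)c(OC)c(OC)c2)[C@H](C)CC=O)cc(OCc3ccccc3)c1OC | intermediate
13 | (3R,4R)-4-{[3-(benzyloxy)-4,5-dimethoxyphenyl]methoxy}-3-methyl-4-(3,4,5-trimethoxyphenyl)butanoic acid | COc1cc(CO[C@@H](c2cc(OC)c(OC)c(OC)c2)[C@H](C)CC(=O)O)cc(OCc3ccccc3)c1OC | intermediate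
14 | methyl (3R,4R)-4-{[3-(benzyloxy)-4,5-dimethoxyphenyl]methoxy}-3-methyl-4-(3,4,5-trimethoxyphenyl)butanoate | COc1cc(CO[C@@H](c2cc(OC)c(OC)c(OC)c2)[C@H](C)CC(=O)OC)cc(OCc3ccccc3)c1OC | intermediate
15 | methyl (3R,4R)-2-benzoyl-4-{[3-(benzyloxy)-4,5-dimethoxyphenyl]methoxy}-3-methyl-4-(3,4,5-trimethoxyphenyl)butanoate (both C2 epimers) | COc1cc(CO[C@@H](c2cc(OC)c(OC)c(OC)c2)[C@H](C)C(C(=O)c2ccccc2)C(=O)OC)cc(OCc3ccccc3)c1OC | intermediate
16 | methyl (3R,4R)-4-{[3-(benzyloxy)-4,5-dimethoxyphenyl]methoxy}-2-diazo-3-methyl-4-(3,4,5-trimethoxyphenyl)butanoate | COc1cc(CO[C@@H](c2cc(OC)c(OC)c(OC)c2)[C@H](C)C(=[N+]=[N-])C(=O)OC)cc(OCc3ccccc3)c1OC | intermediate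
17 | methyl (2S,3R,4R,5R)-2-[3-(benzyloxy)-4,5-dimethoxyphenyl]-4-methyl-5-(3,4,5-trimethoxyphenyl)oxolane-3-carboxylate (ester cis to the C2 aryl) | COc1cc([C@H]2O[C@@H](c3cc(OC)c(OC)c(OC)c3)[C@H](C)[C@H]2C(=O)OC)cc(OCc4ccccc4)c1OC | intermediate
18 | methyl (2S,3S,4R,5R)-2-[3-(benzyloxy)-4,5-dimethoxyphenyl]-4-methyl-5-(3,4,5-trimethoxyphenyl)oxolane-3-carboxylate | COc1cc([C@H]2O[C@@H](c3cc(OC)c(OC)c(OC)c3)[C@H](C)[C@@H]2C(=O)OC)cc(OCc4ccccc4)c1OC | intermediate
19 | [(2S,3R,4R,5R)-2-[3-(benzyloxy)-4,5-dimethoxyphenyl]-4-methyl-5-(3,4,5-trimethoxyphenyl)oxolan-3-yl]methanol | COc1cc([C@H]2O[C@@H](c3cc(OC)c(OC)c(OC)c3)[C@H](C)[C@@H]2CO)cc(OCc4ccccc4)c1OC | intermediate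
20 | [(2S,3R,4R,5R)-2-[3-(benzyloxy)-4,5-dimethoxyphenyl]-4-methyl-5-(3,4,5-trimethoxyphenyl)oxolan-3-yl]methyl methanesulfonate | COc1cc([C@H]2O[C@@H](c3cc(OC)c(OC)c(OC)c3)[C@H](C)[C@@H]2COS(C)(=O)=O)cc(OCc4ccccc4)c1OC | intermediate
21 | (2S,3S,4R,5R)-2-[3-(benzyloxy)-4,5-dimethoxyphenyl]-3,4-dimethyl-5-(3,4,5-trimethoxyphenyl)oxolane | COc1cc([C@H]2O[C@@H](c3cc(OC)c(OC)c(OC)c3)[C@H](C)[C@@H]2C)cc(OCc4ccccc4)c1OC | intermediate
22 | 5-[(2S,3S,4R,5R)-3,4-dimethyl-5-(3,4,5-trimethoxyphenyl)oxolan-2-yl]-2,3-dimethoxyphenol | COc1cc([C@H]2O[C@@H](c3cc(OC)c(OC)c(OC)c3)[C@H](C)[C@@H]2C)cc(O)c1OC | target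

**Totals**

Total step count: 14. Longest linear sequence: 13 steps (5 → 6 → 7 → 8 → 9 → … → 22); 11 steps counted from 1.

**Steps most likely to fail**

1. Step 10. What may go wrong: hydride migration from the tertiary C4–H to the carbenoid carbon, which gives an unsaturated ester and no ring; carbenoid attack on the electron-rich trimethoxyphenyl ring; a weak cis preference between C2 and C5 during insertion; or a weak thermodynamic bias at C3 during the methoxide equilibration. Fallback (sets out from 4, uses 6, comes back at 19): the ring is closed by C–O bond formation instead, and C3 is set by substrate control in a lactone enolate. Hydroboration–oxidation of 4 (9-BBN; NaOH, H2O2) should give (1R,2R)-2-methyl-1-(3,4,5-trimethoxyphenyl)butane-1,4-diol F1. Oxidative lactonisation (TEMPO, PhI(OAc)2, CH2Cl2) should give (4R,5R)-4-methyl-5-(3,4,5-trimethoxyphenyl)oxolan-2-one F2. Its lithium enolate (LiHMDS, THF, −78 °C) should add to aldehyde 6 anti to the C4 methyl group to give (3S,4R,5R)-3-{[3-(benzyloxy)-4,5-dimethoxyphenyl](hydroxy)methyl}-4-methyl-5-(3,4,5-trimethoxyphenyl)oxolan-2-one F3 as carbinol epimers; this anti addition translates into the cis relationship of the C3 and C4 substituents of the final ring. LiAlH4 should reduce it to (2R,3R,4R)-2-{[3-(benzyloxy)-4,5-dimethoxyphenyl](hydroxy)methyl}-3-methyl-4-(3,4,5-trimethoxyphenyl)butane-1,4-diol F4. TIPSCl and imidazole should silylate only the primary hydroxyl, giving the primary triisopropylsilyl ether of that triol F5. Catalytic p-TsOH in CH2Cl2 should ionise a benzylic hydroxyl and close the 2,5-diaryl ring with each aryl trans to its neighbour, giving triisopropyl{[(2S,3R,4R,5R)-2-[3-(benzyloxy)-4,5-dimethoxyphenyl]-4-methyl-5-(3,4,5-trimethoxyphenyl)oxolan-3-yl]methoxy}silane F6. TBAF then releases 19.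

2. Step 9. What may go wrong: incomplete or reversible Claisen benzoylation of the β-branched ester under NaH at reflux, or decomposition of the α-alkyl diazo ester during the transfer and handling. Fallback (sets out from 14, comes back at 16): nitrogen is introduced by electrophilic azidation and the diazo group is made by diazotisation. The potassium enolate of 14 (KHMDS, THF, −78 °C) with 2,4,6-triisopropylbenzenesulfonyl azide and an acetic acid quench should give methyl (3R,4R)-2-azido-4-{[3-(benzyloxy)-4,5-dimethoxyphenyl]methoxy}-3-methyl-4-(3,4,5-trimethoxyphenyl)butanoate F7 as C2 epimers. Staudinger reduction (PPh3, THF/H2O) should give methyl (3R,4R)-2-amino-4-{[3-(benzyloxy)-4,5-dimethoxyphenyl]methoxy}-3-methyl-4-(3,4,5-trimethoxyphenyl)butanoate F8. Isoamyl nitrite with catalytic acetic acid in warm CHCl3 should then convert the α-amino ester into 16.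

3. Step 14. What may go wrong: hydrogenolytic opening of the doubly benzylic ring C–O bonds at C2 or C5 competing with removal of the benzyl ether. Fallback (sets out from 21, comes back at 22): non-reductive debenzylation with BCl3 and pentamethylbenzene as cation scavenger in CH2Cl2 at −78 °C. This cleaves aryl benzyl ethers in preference to aryl methyl ethers; the short time and low temperature are meant to keep the ring ether from ionising.

Further compounds
F1 | step 10 | (1R,2R)-2-methyl-1-(3,4,5-trimethoxyphenyl)butane-1,4-diol | O[C@@H](c1cc(OC)c(OC)c(OC)c1)[C@H](C)CCO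
F2 | step 10 | (4R,5R)-4-methyl-5-(3,4,5-trimethoxyphenyl)oxolan-2-one | O1[C@@H](c2cc(OC)c(OC)c(OC)c2)[C@H](C)CC1=O
F3 | step 10 | (3S,4R,5R)-3-{[3-(benzyloxy)-4,5-dimethoxyphenyl](hydroxy)methyl}-4-methyl-5-(3,4,5-trimethoxyphenyl)oxolan-2-one (carbinol epimers) | O1[C@@H](c2cc(OC)c(OC)c(OC)c2)[C@H](C)[C@@H](C(O)c2cc(OC)c(OC)c(OCc3ccccc3)c2)C1=O
F4 | step 10 | (2R,3R,4R)-2-{[3-(benzyloxy)-4,5-dimethoxyphenyl](hydroxy)methyl}-3-methyl-4-(3,4,5-trimethoxyphenyl)butane-1,4-diol (carbinol epimers) | O[C@@H](c1cc(OC)c(OC)c(OC)c1)[C@H](C)[C@@H](C(O)c1cc(OC)c(OC)c(OCc2ccccc2)c1)CO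
F5 | step 10 | primary triisopropylsilyl ether of the triol F4, same configuration | O[C@@H](c1cc(OC)c(OC)c(OC)c1)[C@H](C)[C@@H](C(O)c1cc(OC)c(OC)c(OCc2ccccc2)c1)CO[Si](C(C)C)(C(C)C)C(C)C
F6 | step 10 | triisopropyl{[(2S,3R,4R,5R)-2-[3-(benzyloxy)-4,5-dimethoxyphenyl]-4-methyl-5-(3,4,5-trimethoxyphenyl)oxolan-3-yl]methoxy}silane | COc1cc([C@H]2O[C@@H](c3cc(OC)c(OC)c(OC)c3)[C@H](C)[C@@H]2CO[Si](C(C)C)(C(C)C)C(C)C)cc(OCc4ccccc4)c1OC
F7 | step 9 | methyl (3R,4R)-2-azido-4-{[3-(benzyloxy)-4,5-dimethoxyphenyl]methoxy}-3-methyl-4-(3,4,5-trimethoxyphenyl)butanoate (C2 epimers) | COc1cc(CO[C@@H](c2cc(OC)c(OC)c(OC)c2)[C@H](C)C(N=[N+]=[N-])C(=O)OC)cc(OCc3ccccc3)c1OC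
F8 | step 9 | methyl (3R,4R)-2-amino-4-{[3-(benzyloxy)-4,5-dimethoxyphenyl]methoxy}-3-methyl-4-(3,4,5-trimethoxyphenyl)butanoate (C2 epimers) | COc1cc(CO[C@@H](c2cc(OC)c(OC)c(OC)c2)[C@H](C)C(N)C(=O)OC)cc(OCc3ccccc3)c1OC
F0 | step 14 | none | none
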